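| flask | starting material | coupling partner | second substrate | third substrate | remark | time |
|---|---|---|---|---|---|---|
| maple | 10 mM | 11 mM | 2 mM | 50 mM | run made earlier |  |
| ash | 10 mM | 11 mM | 1 mM | 50 mM | run made earlier |  |
| alder | 10 mM | 11 mM | 4 mM | 50 mM | run made earlier |  |
| Wednesday's | 10 mM | 11.0 mM (fed, over 5.0 h) | 2.00 mM | 50.0 mM | all else is in the flask from the start; the feed brings no volume worth counting | 6.0 h |
| Sunday's | 10 mM | 11.0 mM (in portions, 2, over 5.0 h) | 2.00 mM | 50.0 mM | first portion at the start, last at 5.0 h | 6.0 h |
| Thursday's | 10 mM | 11.0 mM | 2.00 mM | 50.0 mM | everything together at the start | 6.0 h |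
| Tuesday's | 10 mM | 11.0 mM | 2.00 mM | 50.0 mM (fed, over 5.0 h) | all else is in the flask from the start; the feed brings no volume worth counting | 6.0 h |

| run | time / h | target / % | isomer of the product / % |
|---|---|---|---|
| maple | 0.417 | 0.8 | 1.2 |
| maple | 1.33 | 2.4 | 3.7 |
| maple | 2.00 | 1.5 | 5.0 |
| maple | 3.00 | 1.8 | 6.7 |
| maple | 5.00 | 1.4 | 8.1 |
| maple | 6.00 | 0.4 | 8.8 |
| ash | 1.33 | 2.6 | 3.9 |
| ash | 2.50 | 2.0 | 6.8 |
| ash | 4.00 | 1.9 | 7.8 |
| ash | 5.00 | 0.4 | 8.0 |
| ash | 6.00 | 1.6 | 8.2 |
| ash | 8.00 | 1.3 | 8.2 |
| alder | 1.33 | 2.2 | 3.4 |
| alder | 2.50 | 1.6 | 5.7 |
| alder | 4.00 | 1.8 | 7.2 |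
| alder | 5.00 | 1.0 | 7.1 |
| alder | 6.00 | 1.1 | 6.5 |
| alder | 8.00 | 2.0 | 9.1 |

(scatter of a reading: 0.5 percentage points)

- the flask with the highest share of target in target plus isomer of the product ("all alike" if they lie within 1.5 percentage points) (Wednesday's / Sunday's / Thursday's / Tuesday's / all alike)
- share of target in target plus isomer of the product at the end, Wednesday's
- share of target in target plus isomer of the product at the end, Sunday's
- share of target in target plus isomer of the product at the end, Thursday's
- share of target in target plus isomer of the product at the end, Tuesday's

Product read early is richer in target than product read late: at 1.33 h the maple, ash and alder runs together show a mean total of target plus isomer of the product, M_e = 6.07%, with target share s_e = 39.6%, whereas their readings from 5.00 h on give a plateau M_q = 9.15% with share s_q = 12.6%. Taking the coupling partner as lost in pseudo-first-order fashion, product is born at a rate falling as exp(−λt), and M_e against M_q reads λ = 0.818 /h.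

If product is born as target and relaxes toward s_q at rate k, integrating birth and relaxation together gives, for a dose D of eventual product at age a, an excess X = Dλ(exp(−λa) − exp(−ka))/(k − λ), and the share is s = s_q + (1 − s_q)X/M, with M all product made. The early readings have X/M = 0.309, so dropping exp(−ka) gives k ≈ 2.16 /h. Sunday's flask is reckoned to make half the plateau per portion, the last aged 1.00 h; M is then 77.6% of plateau, and with the excess of the last portion counted and that of the first dropped, s = 23.7%.

The weak link is the dropped term, 0.0565 against exp(−λt) = 0.337. Put back once, it gives k = 1.94 /h, the relaxation rate of the target share, hence 24.8% for Sunday's and 13.0% for Thursday's. The maple, ash and alder runs each held 50 mM of third substrate, so this reckoning gives no figure for Tuesday's.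

The forecast gives 22% for Wednesday's, 23% for Sunday's, 15% for Thursday's and 16% for Tuesday's, with Sunday's highest, on the ground “Fresh product therefore carries more target.” Its Sunday's figure lies below the reckoning here, its Thursday's figure above.

The flasks end at 19.1% for Wednesday's, 24.8% for Sunday's, 13.1% for Thursday's and 13.2% for Tuesday's, so Sunday's leads. At 6.00 h Sunday's still holds 23% of its coupling partner. Wednesday's puts k to use: over 5.0 h the steady feed is taken to make product at the plateau divided by that time, so the excess at the end of feeding is about that rate over k, and carrying it through the last 1.00 h, with the coupling partner still in Wednesday's flask reckoned to go on making product at a falling rate, gives s = 19.2%.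

    starting material + coupling partner → target (k = 0.114 /M/min)
    second substrate + coupling partner → second product (k = 0.548 /M/min)
    third substrate + coupling partner → third product (k = 0.0418 /M/min)
    target ⇌ isomer of the product (K = 7.00, k = 0.0279 /min)
    coupling partner → decomposed reagent (k = 0.00901 /min)

Sunday's flask read at 25 h has its last portion aged 20.0 h, which is 38.8 times 1/k, and the same reckoning gives s = 12.6%. The simulation gives 12.5%.

The earlier runs and the new flask were generated by integration from invented constants; scatter was added.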